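**Plan**
- Retrosynthesis: the pyrrole bonds N11–C11a and N12–C11b are cut first, leading back to a 3,6-bis(2-nitroaryl)catechol. The central-ring bonds C4b–C11b and C6a–C11a are cut next, giving diethyl oxalate and (Z)-1,4-bis(4-chloro-2-nitrophenyl)-2,3-dimethoxybut-2-ene. The two aryl–CH2 bonds are cut last.
- Enabling feature: C11a and C11b, the adjacent N-bearing carbons of the central benzene ring, are a C2 unit at the oxalate oxidation level. Their neighbours C4b and C6a sit ortho to nitrogen on the outer rings, so in a dinitro precursor they are acidic o-nitrobenzylic CH2 groups.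
- Forward order: Z-configured C4 enediol ether unit, then the diaryl butene, then the central benzene ring by oxalate benzannulation, then both pyrrole rings by double C–N ring closure.
- Stereochemistry: the target has no stereocentre. The only stereochemical element on the way is the Z alkene of the enediol ether, set by cis-1,4-diboration of the diene and carried unchanged into the key step.

Key step: step 4

Assumption: 2,3-dimethoxybuta-1,3-diene is taken as a purchased diene (otherwise two known steps from butane-2,3-dione and trimethyl orthoformate).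
Remark: the aryl–aryl axes of 10–12 are hindered, so these compounds may appear as slowly interconverting rotamers; this is without consequence because both axes end up in planar rings in step 7.

Step 1
Reactants: 1 2,3-dimethoxybuta-1,3-diene
Product: 3 (Z)-2,3-dimethoxybut-2-ene-1,4-diol, via Z-1,4-bis(pinacolboronate) 2 (not isolated)
Conditions: B2pin2 (1.05 equiv), Pt(PPh3)4 (3 mol%), toluene, 80 °C; then 3 M NaOH, 30% H2O2, THF, 0 °C → rt; basic work-up
Reagents that add atoms: bis(pinacolato)diboron, CC1(C)OB(OC1(C)C)B1OC(C)(C)C(C)(C)O1 (boron groups of 2); hydrogen peroxide, OO (oxygen atoms of 3)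
Why: Platinum(0)-catalysed 1,4-diboration of the s-cis diene (Miyaura diene diboration) places both boryl groups at the termini and leaves a Z tetrasubstituted alkene; alkaline peroxide then replaces each C–B by C–OH with retention, so the two CH2OH groups are cis by construction.

Step 2
Reactants: 3 (Z)-2,3-dimethoxybut-2-ene-1,4-diol
Product: 4 dimethyl (Z)-(2,3-dimethoxybut-2-ene-1,4-diyl) bis(carbonate)
Conditions: ClCO2Me (2.5 equiv), pyridine, DMAP (cat.), CH2Cl2, 0 °C
Reagents that add atoms: methyl chloroformate, COC(=O)Cl
Why: Acylation of the two primary allylic alcohols to carbonates under basic conditions leaves the acid-sensitive enol ether and its geometry untouched.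

Step 3
Reactants: 4 dimethyl (Z)-(2,3-dimethoxybut-2-ene-1,4-diyl) bis(carbonate); 5 (4-chloro-2-nitrophenyl)boronic acid
Product: 6 (Z)-1,4-bis(4-chloro-2-nitrophenyl)-2,3-dimethoxybut-2-ene
Conditions: 5 (2.6 equiv), Pd2(dba)3 (2.5 mol%), PPh3 (10 mol%), THF, 50 °C, no added base; Et3N-deactivated silica
Reagents that add atoms: none
Why: In this base-free allyl–aryl Suzuki–Miyaura coupling, Pd(0) ionizes each allylic carbonate to a π-allyl complex, the released methoxide activates the boronic acid, and reductive elimination at the unhindered CH2 terminus should give the linear product with the Z geometry kept, because syn–anti exchange would require a tertiary σ-allyl palladium.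

Step 4
Reactants: 6 (Z)-1,4-bis(4-chloro-2-nitrophenyl)-2,3-dimethoxybut-2-ene; 7 diethyl oxalate
Product: 10 3,6-bis(4-chloro-2-nitrophenyl)-4,5-dimethoxybenzene-1,2-diol, via acyclic keto ester 8 (not isolated), via cyclohexene-1,2-dione 9 (not isolated)
Conditions: 7 (1.05 equiv), KOt-Bu (3.0 equiv), THF (0.02 M), N2, −20 °C → rt; then degassed 1 M HCl, Na2S2O4 wash
Reagents that add atoms: none
Why: Proposed new method: tert-butoxide removes an o-nitrobenzylic (and allylic) proton of 6, the nitronate-type carbanion is C-acylated at its benzylic carbon by one ester group of 7 as in a Reissert condensation, and the resulting α-keto ester 8 sits as its enolate, which masks the ketone and leaves the ester as the only electrophile. A second benzylic deprotonation then allows a Dieckmann-type 6-exo-trig attack on that ester carbon, closing the central ring as dione 9 with the new bonds C4b–C11b and C6a–C11a, and two enolizations aromatize it irreversibly to the catecholate of 10. The closest known reaction types are the Reissert condensation of o-nitrotoluenes with diethyl oxalate and the two-fold Claisen (Hinsberg-type) condensation of oxalate with bis(methylene) compounds held cis by a ring, a role played here by the Z enediol ether. No stereocentre survives, since the sp3 centres of 8 and 9 are erased on enolization. The step needs cis benzylic carbons (secured by the Z geometry from step 1), acylation at the benzylic and not the methoxy-bearing allylic terminus (secured by higher charge density and lower hindrance at the benzylic carbon), and ring closure in preference to a second intermolecular acylation or proton return at the allylic terminus (favoured by one equivalent of oxalate, high dilution and an aprotic medium with excess strong base).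

Step 5
Reactants: 10 3,6-bis(4-chloro-2-nitrophenyl)-4,5-dimethoxybenzene-1,2-diol
Product: 11 3,6-bis(4-chloro-2-nitrophenyl)-4,5-dimethoxy-1,2-phenylene bis(trifluoromethanesulfonate)
Conditions: Tf2O (2.4 equiv), pyridine, CH2Cl2, −20 → 0 °C
Reagents that add atoms: trifluoromethanesulfonic anhydride, O=S(=O)(OS(=O)(=O)C(F)(F)F)C(F)(F)F
Why: O-Sulfonylation of both phenols turns the two oxalate-derived oxygens into leaving groups, marking C11a and C11b for nitrogen while the methyl ethers at C5 and C6 stay inert.

Step 6
Reactants: 11 3,6-bis(4-chloro-2-nitrophenyl)-4,5-dimethoxy-1,2-phenylene bis(trifluoromethanesulfonate)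
Product: 12 3,6-bis(2-amino-4-chlorophenyl)-4,5-dimethoxy-1,2-phenylene bis(trifluoromethanesulfonate)
Conditions: H2 (1 atm), 5% Pt(S)/C, EtOAc, rt
Reagents that add atoms: none
Why: Chemoselective catalytic hydrogenation over sulfided platinum reduces both nitro groups to anilines without hydrogenolysis of the aryl chlorides or the aryl triflates.

Step 7
Reactants: 12 3,6-bis(2-amino-4-chlorophenyl)-4,5-dimethoxy-1,2-phenylene bis(trifluoromethanesulfonate)
Product: 13 borregomycin E (2,9-dichloro-5,6-dimethoxy-11,12-dihydroindolo[2,3-a]carbazole)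
Conditions: Pd2(dba)3 (5 mol%), Xantphos (12 mol%), Cs2CO3 (3 equiv), toluene, 100 °C
Reagents that add atoms: none
Why: A double intramolecular Buchwald–Hartwig amination joins each aniline nitrogen to the neighbouring triflate-bearing carbon, closing both five-membered rings; a Pd/Xantphos catalyst with a weak carbonate base should insert into aryl triflates but not into the chlorides of the electron-rich rings and should not cleave the triflate S–O bond.

**Compound list**
1 | 2,3-dimethoxybuta-1,3-diene | C=C(OC)C(=C)OC | starting material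
2 | (Z)-2,3-dimethoxy-1,4-bis(4,4,5,5-tetramethyl-1,3,2-dioxaborolan-2-yl)but-2-ene | CO/C(CB1OC(C)(C)C(C)(C)O1)=C(OC)/CB1OC(C)(C)C(C)(C)O1 | intermediate
3 | (Z)-2,3-dimethoxybut-2-ene-1,4-diol | CO/C(CO)=C(OC)/CO | intermediate
4 | dimethyl (Z)-(2,3-dimethoxybut-2-ene-1,4-diyl) bis(carbonate) | CO/C(COC(=O)OC)=C(OC)/COC(=O)OC | intermediate
5 | (4-chloro-2-nitrophenyl)boronic acid | OB(O)c1ccc(Cl)cc1[N+](=O)[O-] | starting material
6 | (Z)-1,4-bis(4-chloro-2-nitrophenyl)-2,3-dimethoxybut-2-ene | CO/C(Cc1ccc(Cl)cc1[N+](=O)[O-])=C(OC)/Cc1ccc(Cl)cc1[N+](=O)[O-] | intermediate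
7 | diethyl oxalate | CCOC(=O)C(=O)OCC | starting material
8 | ethyl (Z)-3,6-bis(4-chloro-2-nitrophenyl)-4,5-dimethoxy-2-oxohex-4-enoate (racemic at C3) | CCOC(=O)C(=O)C(c1ccc(Cl)cc1[N+](=O)[O-])/C(OC)=C(OC)\Cc1ccc(Cl)cc1[N+](=O)[O-] | intermediate
9 | 3,6-bis(4-chloro-2-nitrophenyl)-4,5-dimethoxycyclohex-4-ene-1,2-dione (mixture of stereoisomers) | COC1=C(OC)C(c2ccc(Cl)cc2[N+](=O)[O-])C(=O)C(=O)C1c1ccc(Cl)cc1[N+](=O)[O-] | intermediate
10 | 3,6-bis(4-chloro-2-nitrophenyl)-4,5-dimethoxybenzene-1,2-diol | COc1c(OC)c(-c2ccc(Cl)cc2[N+](=O)[O-])c(O)c(O)c1-c1ccc(Cl)cc1[N+](=O)[O-] | intermediate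
11 | 3,6-bis(4-chloro-2-nitrophenyl)-4,5-dimethoxy-1,2-phenylene bis(trifluoromethanesulfonate) | COc1c(OC)c(-c2ccc(Cl)cc2[N+](=O)[O-])c(OS(=O)(=O)C(F)(F)F)c(OS(=O)(=O)C(F)(F)F)c1-c1ccc(Cl)cc1[N+](=O)[O-] | intermediate
12 | 3,6-bis(2-amino-4-chlorophenyl)-4,5-dimethoxy-1,2-phenylene bis(trifluoromethanesulfonate) | COc1c(OC)c(-c2ccc(Cl)cc2N)c(OS(=O)(=O)C(F)(F)F)c(OS(=O)(=O)C(F)(F)F)c1-c1ccc(Cl)cc1N | intermediate
13 | borregomycin E (2,9-dichloro-5,6-dimethoxy-11,12-dihydroindolo[2,3-a]carbazole) | COc1c(OC)c2c3ccc(Cl)cc3[nH]c2c2[nH]c3cc(Cl)ccc3c12 | target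

**Step count:** 7 steps in total; longest linear sequence 7 steps (1 → 3 → 4 → 6 → 10 → 11 → 12 → 13).

**Steps most likely to fail**

1. Step 4 (proposed new method). The nitrobenzyl anion may be reprotonated at the methoxy-bearing allylic carbon, which moves the double bond into conjugation and then allows loss of methoxide. Acylation may occur at both ends by two oxalate molecules without ring closure, and the anions may dimerize oxidatively by electron transfer to the nitroarene. Fallback with known reactions, setting out from boronic acid 5 and returning at 13: commercial 1,2-dibromo-4,5-dimethoxybenzene is magnesiated twice between OMe and Br (TMPMgCl·LiCl, THF, −20 °C) and quenched with iodine to give 1,2-dibromo-3,6-diiodo-4,5-dimethoxybenzene F1. Suzuki–Miyaura coupling of 5 at the two C–I bonds (Pd(OAc)2, SPhos, K3PO4, toluene/H2O) gives 1,2-dibromo-3,6-bis(4-chloro-2-nitrophenyl)-4,5-dimethoxybenzene F2. Fe/NH4Cl reduces both nitro groups to 2,2'-(2,3-dibromo-5,6-dimethoxy-1,4-phenylene)bis(5-chloroaniline) F3, and double intramolecular Buchwald–Hartwig amination at the C–Br bonds under the conditions of step 7 gives 13.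

2. Step 3. Syn–anti isomerization of the π-allyl intermediates would erode the Z geometry, and slow transmetalation with protodeboronation of the ortho-nitro boronic acid would stall the coupling. Fallback without a π-allyl complex, setting out from diol 3 and returning at 6: 3 is phosphorylated (ClP(O)(OEt)2, pyridine) to (Z)-2,3-dimethoxybut-2-ene-1,4-diyl tetraethyl bis(phosphate) F4. This is displaced at both primary carbons by (4-chloro-2-nitrophenyl)magnesium chloride F5, made from 4-chloro-1-iodo-2-nitrobenzene and PhMgCl in THF at −40 °C, under Li2CuCl4 catalysis; this SN2-type copper coupling keeps alkene geometry in neryl-type substrates.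

3. Step 7. Oxidative addition at the hindered, electron-rich triflates may be sluggish, insertion into the aryl chlorides may compete, and the base may cleave the triflate S–O bonds. Fallback by condensation instead of cross-coupling, setting out from catechol 10 and returning at 13: hydrogenation (H2, Pt(S)/C) gives 3,6-bis(2-amino-4-chlorophenyl)-4,5-dimethoxybenzene-1,2-diol F6. Ag2O oxidizes the catechol to 3,6-bis(2-amino-4-chlorophenyl)-4,5-dimethoxycyclohexa-3,5-diene-1,2-dione F7, whose anilines condense 5-exo-trig onto the adjacent carbonyl groups to give the quinone diimine 2,9-dichloro-5,6-dimethoxyindolo[2,3-a]carbazole F8. Na2S2O4 in the same flask reduces F8 to 13.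

**Further compounds**
F1 | step 4 | 1,2-dibromo-3,6-diiodo-4,5-dimethoxybenzene | COc1c(OC)c(I)c(Br)c(Br)c1I
F2 | step 4 | 1,2-dibromo-3,6-bis(4-chloro-2-nitrophenyl)-4,5-dimethoxybenzene | COc1c(OC)c(-c2ccc(Cl)cc2[N+](=O)[O-])c(Br)c(Br)c1-c1ccc(Cl)cc1[N+](=O)[O-]
F3 | step 4 | 2,2'-(2,3-dibromo-5,6-dimethoxy-1,4-phenylene)bis(5-chloroaniline) | COc1c(OC)c(-c2ccc(Cl)cc2N)c(Br)c(Br)c1-c1ccc(Cl)cc1N
F4 | step 3 | (Z)-2,3-dimethoxybut-2-ene-1,4-diyl tetraethyl bis(phosphate) | CCOP(=O)(OCC)OC/C(OC)=C(OC)\COP(=O)(OCC)OCC
F5 | step 3 | (4-chloro-2-nitrophenyl)magnesium chloride | [O-][N+](=O)c1cc(Cl)ccc1[Mg]Cl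
F6 | step 7 | 3,6-bis(2-amino-4-chlorophenyl)-4,5-dimethoxybenzene-1,2-diol | COc1c(OC)c(-c2ccc(Cl)cc2N)c(O)c(O)c1-c1ccc(Cl)cc1N
F7 | step 7 | 3,6-bis(2-amino-4-chlorophenyl)-4,5-dimethoxycyclohexa-3,5-diene-1,2-dione | COC1=C(c2ccc(Cl)cc2N)C(=O)C(=O)C(c2ccc(Cl)cc2N)=C1OC
F8 | step 7 | 2,9-dichloro-5,6-dimethoxyindolo[2,3-a]carbazole (quinone diimine) | COC1=C2c3ccc(Cl)cc3N=C2C2=Nc3cc(Cl)ccc3C2=C1OC
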